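The target follows the electrophile lost: at 4.00 min the spring run reads 96.6% target with 4.2% electrophile left, so the part reacted can be taken from the electrophile remaining.

| flask | electrophile | nucleophile | protic impurity | remark | time |
|---|---|---|---|---|---|
| summer | 5 mM | 3 equiv | 1.5 mM | run made earlier |  |
| spring | 5 mM | 5.1 equiv | 1.5 mM | run made earlier |  |
| Wednesday's | 5.0 mM | 2.50 equiv | 1.50 mM |  | 4.0 min |
| Tuesday's | 5.0 mM | 3.80 equiv | 1.50 mM |  | 4.0 min |

| run | time / min | electrophile / % | target / % |
|---|---|---|---|
| summer | 0.250 | 85.0 | 14.9 |
| summer | 0.833 | 60.8 | 38.9 |
| summer | 1.33 | 49.7 | 51.8 |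
| summer | 2.00 | 37.4 | 62.6 |
| summer | 3.00 | 27.0 | 72.2 |
| summer | 4.00 | 20.6 | 80.8 |
| spring | 0.333 | 68.3 | 31.4 |
| spring | 0.500 | 57.4 | 42.3 |
| spring | 0.833 | 41.1 | 58.6 |
| spring | 1.33 | 26.9 | 73.8 |
| spring | 2.50 | 10.4 | 89.8 |
| spring | 4.00 | 4.2 | 96.6 |

(each reading ± 0.5 percentage points)



1. part of the electrophile that has reacted at the end, Wednesday's
2. part of the electrophile that has reacted at the end, Tuesday's
3. what raising the equivalents of nucleophile from its lowest to its highest value here does to the part of the electrophile that has reacted (changes below 5 percentage points count as none) (it falls / it rises / no change)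

Let N = ln(charged/remaining) be the number of time constants the electrophile has passed at a given time. At 4.00 min, N is 1.58 in the summer run at 3 equiv and 3.17 in the spring run at 5.1 equiv, with the other charges equal. Joining these two ends by a power law gives n = 1.31. This equivalents exponent is the rise of ln N per rise of ln(equivalents), at fixed time and fixed other charges. A pseudo-first-order decay whose rate constant is proportional to the nucleophile charged has n = 1, and the reading stands higher.

My reckoning from n puts Tuesday's, inside the two runs, at N = 2.15, which is 88.4% reacted. Wednesday's, just below the summer run, comes to N = 1.24, which is 71.2% reacted.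

Now the question turned round. For no change, Tuesday's would have to end within 5 percentage points of Wednesday's, and with Wednesday's held at its reckoned N that asks for n below 0.340. A fall asks for n below 0. The runs read 3.85 times the first limit, so this reckoning gives a rise.

The forecast gives 72% for Wednesday's, 88% for Tuesday's and it rises: “Conversion rises with equivalents”.

The flask gives 71.5% for Wednesday's and 89.5% for Tuesday's, and it rises by 18 points.

    electrophile + nucleophile → acid set free + target (k = 0.852 /M/s)
    nucleophile + acid set free ⇌ protonated nucleophile, settled at all times (K = 43000 /M)
    nucleophile + acid set free ⇌ idle adduct, settled at all times (K = 1200 /M)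
    nucleophile + protic impurity → quenched reagent (k = 20.6 /M/s)

For Wednesday's, with the other concentrations held at their charge, the loss of nucleophile to quenched reagent gives a nucleophile half-life of 0.37 min, shorter than the electrophile half-life of 1.1 min by the making of target. At 4.00 min, Wednesday's holds 0% of its protic impurity and 1.50 mM quenched reagent, beside 28.5% electrophile. Between Wednesday's and Tuesday's, the two results put n at 1.40. For a flask like Tuesday's with 1.50 equiv nucleophile, the n of the runs gives 47.1% reacted, and that flask stands at 45.9%.

The runs were generated by integration for substances that don't exist; scatter was added.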